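## Analysis of the target

The target is a flavone: a benzo ring A is fused to a 4-pyranone ring C that carries the phenyl ring B at C2. Ring A bears a methoxy group at C5, a free hydroxyl at C7 and a piperidin-2-yl ring joined through C2′ to C8, so it is fully substituted except at C6, and C8 lies between the oxygens on C7 and C8a. The only stereocentre is C2′ (R), benzylic and α to the secondary amine; with no second centre to relate it to, it must be set absolutely. The C7 hydroxyl and the C2′–N bond make up an ortho-hydroxybenzylamine, which can open reversibly to an ortho-quinone methide and can ionise in strong acid. The amine and the phenol are therefore best freed last and under mild, neutral conditions. The C5 methyl ether, peri to the C4 carbonyl, rules out boron trihalides, and the C2=C3 bond of ring C must survive any reduction. The hard parts are telling three ring-A oxygens apart, making the crowded C8–C2′ bond with absolute control, and building ring C without touching C2′. Two features carry the plan. C4 is bonded to C4a, ortho to the oxygen on C8a, so ring C can grow from a salicylaldehyde whose formyl carbon becomes C4, while C3, C2 and ring B arrive as one benzoylcarbene unit. Before ring C exists the aryl group is symmetric about the C8–C5 axis, so the later O1 and O7 need not be distinguished until a formyl group is placed next to one of them.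

## Retrosynthetic reasoning

**22 to 21.** The last operation only removes protecting groups: the O7–benzyl and N–benzyloxycarbonyl bonds are cut, leading back to 21. Both fall in one neutral hydrogenolysis, so the ortho-hydroxybenzylamine appears only in the final flask. A benzyl rather than a tert-butyl carbamate is used because it shortens the endgame to one step and is the safer carbamate under the Lewis-acidic cations of the ring-forming step.

**21 to 15 and 19.** Ring C is cut at C4–C3 and at O1–C2. This removes one ring and two skeletal bonds and takes away C2, C3 and ring B as a single piece. It leaves salicylaldehyde 15, whose formyl carbon is the later C4 and whose ortho hydroxyl is the later O1. A cut at C2–C3 or C4–C4a would instead require an ortho-hydroxyaryl ketone and an extra acylation or rearrangement. The forward reaction must activate the formyl C–H of 15 beside a crowded phenol, join it to the carbene carbon of ylide 19 and close the pyranone by dehydration, leaving C2′ alone.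

**19 to 16 and 17.** The ylide is cut at its acyl–carbon bond. It comes from the methylide 18 of salt 16 and acid chloride 17 in one step.

**15 to 14 to 12.** Removing the O-benzyl group gives dihydroxy aldehyde 14, and cutting the bond between the formyl carbon and the ring gives resorcinol 12. In 12 the two open ring positions are interchanged by rotation about the aryl–C2′ bond, so formylation has no regiochemical choice. The formyl group then tells the hydroxyls apart: the one hydrogen-bonded to it becomes O1, and the one para to it is more acidic and takes the benzyl group.

**12 to 10.** This is a change of protecting groups. The N-sulfinyl group and both acetal ethers of 10 leave together in acid through salt 11, and the nitrogen is capped again at once. After this point no step needs acid.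

**10 to 9.** The N1′–C6′ bond is cut. The piperidine closes by intramolecular N-alkylation of a sulfinamide on a primary chloride, with no redox adjustment afterwards.

**9 to 6 and 8 (from 7).** The C2′–C3′ bond is cut, and this is where C2′ is set. Carbons C3′ to C6′ arrive as one nucleophile, 8. The sulfinyl group of 6 both activates the imine and controls the face of attack. The outcome is a pair of separable diastereomers, so the optical purity of everything downstream does not rest on a catalyst acting on a doubly ortho-substituted substrate. A catalytic asymmetric reduction route to the same amine is kept only as a fallback.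

**6 to 4 and 5; 4 to 2 to 1.** The imine comes from aldehyde 4 and auxiliary 5. The formyl carbon of 4, the later C2′, is attached to the later C8 through aryllithium 3. The two acetal groups of 2 direct the metal to the carbon between them, and 2 comes from diol 1.

## Alternatives that were turned down

**Alternative 1:** The piperidine is cut at C2′–C3′ and N1′–C6′. In the forward sense the N-(4-methoxyphenyl) aldimine A1 of aldehyde 4 and silyloxydiene A2 combine under a chiral phosphoric acid: a Mannich addition is followed by ring closure with loss of the methoxy group, giving dihydropyridone A3 with C2′ set.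
- In its favour: the ring and the stereocentre come from one catalytic operation with no stoichiometric auxiliary. On that point it is stronger than the chosen route.
- Against it here: A3 carries a C4′ carbonyl, a C5′=C6′ double bond and an N-aryl group, none of which is in the target. Their removal costs a conjugate reduction, a ketone deoxygenation and an oxidative N-dearylation that the trioxygenated ring A is unlikely to tolerate, followed by reprotection.
- Further doubts: the aldimine is electron-rich and flanked by two ortho substituents, so it is a poor electrophile; the acetal groups meet a Brønsted acid; and ring C still has to be built afterwards.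
- Comparison: the chosen route gives a piperidine with no surplus functionality through separable diastereomers, and spends its catalytic step on ring C, where it adds C2, C3 and ring B at once.

**Alternative 2:** The cut is N1′–C2′. A chiral phosphoric acid protonates ortho-hydroxystyrene A4 at C3′, giving an ortho-quinone methide, and the carbamate nitrogen adds to C2′ to give A5.
- In its favour: A5 is the tert-butyl carbamate analogue of 12, so this is the most direct catalytic entry to the symmetric resorcinol. It uses the free phenols as the activating element instead of protecting them, and either hydroxyl can serve. If the enantioselectivity held, it would beat the chosen route on step count and atom economy for the stereocentre.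
- Against it here: the bond-forming event is reversible, since the same ionisation that closes the ring can reopen it, so the acid can erode the enantiomeric purity. The quinone methide of a trioxygenated ring is a weak electrophile, and a six-membered closure by a carbamate on a flexible tether has no strong organising element.
- Comparison: the chosen route sets C2′ in an irreversible C–C bond formation with the phenols masked and corrects any shortfall by chromatography. It is longer but more certain.

**Alternative 3:** The cuts are C5′–C6′ and N1′–C6′, with C6′ supplied by carbon monoxide A7. Rhodium–bisphosphite hydroformylation of homoallylic carbamate A6 at the terminal carbon gives an aldehyde that condenses with the carbamate N–H to give enecarbamate A8.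
- In its favour: the step is atom-economic, leaves the existing stereocentre untouched, and delivers the nitrogen already as a carbamate. On the reliability of stereocontrol it equals the chosen route, because A6 would come from the same kind of sulfinimine addition.
- Against it here: it needs two C–C bond formations (allylation, then hydroformylation) and a hydrogenation of C5′=C6′ where the chosen route uses one Grignard addition that brings C3′ to C6′ together, followed by a simple N-alkylation. It also needs pressure equipment and control of linear against branched aldehyde, and its acid-labile carbamate cannot survive removal of the acetal groups.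
- Comparison: it is weaker on step economy and no stronger on stereocontrol.

Key step: step 10

Remark on the chemistry: flavone numbering is used (O1, C2–C4, C4a, C5–C8, C8a) with primed piperidine atoms. The descriptor R at C2′ holds from 9 to 22 because nitrogen, the aryl carbon and C3′ keep their order of priority.

## Route

Step 1
Reactants: 1 5-methoxyresorcinol (5-methoxybenzene-1,3-diol)
Product: 2 1-methoxy-3,5-bis(methoxymethoxy)benzene
Conditions: MOMCl, iPr2NEt, CH2Cl2, 0 °C to rt
Reagents that add atoms: chloromethyl methyl ether, COCCl
Why: Williamson-type O-alkylation of both phenols; the methoxymethyl acetals are chosen because they direct and chelate lithium in step 2, tolerate the organometallic steps and leave together with the sulfinyl group in step 6.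

Step 2
Reactants: 2 1-methoxy-3,5-bis(methoxymethoxy)benzene
Product: 4 4-methoxy-2,6-bis(methoxymethoxy)benzaldehyde, via aryllithium 3 (not isolated)
Conditions: n-BuLi, THF, 0 °C; DMF, 0 °C to rt; aq NH4Cl
Reagents that add atoms: N,N-dimethylformamide, CN(C)C=O
Why: Directed ortho-metalation: the carbon between the two acetal ethers is the most acidic and the only one whose lithium is held by two chelating methoxymethyl groups, so 3 should form there rather than at the positions flanked by one acetal and the weaker methoxy director; formylation then marks the carbon that becomes C2′ on the later C8.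

Step 3
Reactants: 4 4-methoxy-2,6-bis(methoxymethoxy)benzaldehyde; 5 (S)-2-methylpropane-2-sulfinamide
Product: 6 (S,E)-N-[4-methoxy-2,6-bis(methoxymethoxy)benzylidene]-2-methylpropane-2-sulfinamide
Conditions: Ti(OEt)4, THF, 60 °C
Reagents that add atoms: none
Why: Lewis-acid-promoted condensation of an aldehyde with a sulfinamide; Ti(OEt)4 activates the hindered, electron-rich carbonyl and consumes the water, the E aldimine is the only stable geometry, and the sulfur configuration is untouched.

Step 4
Reactants: 6 (S,E)-N-[4-methoxy-2,6-bis(methoxymethoxy)benzylidene]-2-methylpropane-2-sulfinamide; 7 1-bromo-4-chlorobutane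
Product: 9 (S)-N-[(1R)-5-chloro-1-[4-methoxy-2,6-bis(methoxymethoxy)phenyl]pentyl]-2-methylpropane-2-sulfinamide, via Grignard reagent 8 (not isolated)
Conditions: 7, Mg, THF, rt; then 6, CH2Cl2, −48 °C to rt; aq NH4Cl; chromatography
Reagents that add atoms: none
Why: Diastereoselective Grignard addition to a tert-butanesulfinyl aldimine: in the non-coordinating solvent magnesium binds the sulfinyl oxygen and the alkyl group is delivered through a six-membered chair transition state with the tert-butyl group equatorial, which for the (S)-sulfinyl E-aldimine means attack on the Re face and the R configuration at C2′. The two ortho acetal groups lie one on each face of the aryl ring and should not bias the facial choice, the minor diastereomer is removed by chromatography, and the primary chloride is inert to the Grignard reagent at these temperatures.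

Step 5
Reactants: 9 (S)-N-[(1R)-5-chloro-1-[4-methoxy-2,6-bis(methoxymethoxy)phenyl]pentyl]-2-methylpropane-2-sulfinamide
Product: 10 (2R)-1-[(S)-tert-butylsulfinyl]-2-[4-methoxy-2,6-bis(methoxymethoxy)phenyl]piperidine
Conditions: NaH, DMF, 0 °C to rt
Reagents that add atoms: none
Why: Intramolecular N-alkylation of the sulfinamide anion on the primary chloride (6-exo-tet) forms N1′–C6′ and the piperidine ring; neither the sulfur centre nor C2′ is acidic enough to epimerise.

Step 6
Reactants: 10 (2R)-1-[(S)-tert-butylsulfinyl]-2-[4-methoxy-2,6-bis(methoxymethoxy)phenyl]piperidine
Product: 12 benzyl (2R)-2-(2,6-dihydroxy-4-methoxyphenyl)piperidine-1-carboxylate, via piperidinium chloride 11 (not isolated)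
Conditions: HCl (3 M in MeOH), rt; concentrate; CbzOSu, NaHCO3, THF/H2O, 0 °C to rt
Reagents that add atoms: N-(benzyloxycarbonyloxy)succinimide, O=C(OCc1ccccc1)ON1C(=O)CCC1=O
Why: Methanolic HCl cleaves the N–S bond and both acetals in one operation (methanol traps the oxocarbenium ions, and the protonated amine cannot ionise at C2′). The crude salt 11 is acylated at once on nitrogen, the far more nucleophilic site, so the free ortho-hydroxybenzylamine is never stored; the benzyl carbamate then survives every step up to the final hydrogenolysis.

Step 7
Reactants: 12 benzyl (2R)-2-(2,6-dihydroxy-4-methoxyphenyl)piperidine-1-carboxylate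
Product: 14 benzyl (2R)-2-(3-formyl-2,6-dihydroxy-4-methoxyphenyl)piperidine-1-carboxylate, via salicyl alcohol 13 (not isolated)
Conditions: (CH2O)n, MgCl2, Et3N, MeCN, 80 °C; cold dilute HCl work-up
Reagents that add atoms: paraformaldehyde (as formaldehyde), C=O
Why: Magnesium-mediated ortho-formylation (Casnati–Skattebøl reaction): the magnesium phenoxide delivers formaldehyde to the adjacent free carbon through a six-membered chelate to give 13, which a second formaldehyde oxidises by Oppenauer-type hydride transfer. The two open positions of 12 are interchanged by rotation about the aryl–C2′ bond, so only one aldehyde can form, and the first formyl group deactivates the ring towards a second.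

Step 8
Reactants: 14 benzyl (2R)-2-(3-formyl-2,6-dihydroxy-4-methoxyphenyl)piperidine-1-carboxylate
Product: 15 benzyl (2R)-2-[6-(benzyloxy)-3-formyl-2-hydroxy-4-methoxyphenyl]piperidine-1-carboxylate
Conditions: BnBr (1.05 equiv), K2CO3, acetone, rt
Reagents that add atoms: benzyl bromide, BrCc1ccccc1
Why: Selective Williamson etherification: the hydroxyl para to the formyl group is the more acidic (a vinylogous carboxylic acid) and is free, whereas the ortho hydroxyl is held in a hydrogen bond to the carbonyl, so one equivalent of benzyl bromide with a mild carbonate base should alkylate only the former.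

Step 9
Reactants: 16 trimethylsulfoxonium iodide; 17 benzoyl chloride
Product: 19 dimethylsulfoxonium benzoylmethylide [2-(dimethyloxosulfuranylidene)-1-phenylethanone], via methylide 18 (not isolated)
Conditions: KOtBu, THF, reflux; then 17, 0 °C to rt
Reagents that add atoms: none
Why: Deprotonation of the sulfoxonium salt gives 18, which is C-acylated by 17; a second equivalent of 18 removes the now acidic proton and gives the carbonyl-stabilised, bench-stable ylide (known acylation of dimethylsulfoxonium methylide).

Step 10
Reactants: 15 benzyl (2R)-2-[6-(benzyloxy)-3-formyl-2-hydroxy-4-methoxyphenyl]piperidine-1-carboxylate; 19 dimethylsulfoxonium benzoylmethylide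
Product: 21 benzyl (2R)-2-[7-(benzyloxy)-5-methoxy-4-oxo-2-phenyl-4H-chromen-8-yl]piperidine-1-carboxylate, via diketone 20 (not isolated)
Conditions: [Cp*RhCl2]2 (2.5 mol %), AgSbF6 (10 mol %), PivOH (1 equiv), ClCH2CH2Cl, 80 °C
Reagents that add atoms: none
Why: This is the known rhodium-catalysed annulation of salicylaldehydes with sulfoxonium ylides to 2-substituted chromones. Chloride abstraction by AgSbF6 gives a cationic trivalent rhodium species that binds the phenoxide of 15 and cleaves the formyl C–H by carboxylate-assisted metalation to a five-membered acyl rhodacycle. Ylide 19 then coordinates through carbon and loses dimethyl sulfoxide to give a rhodium carbene; 1,1-migratory insertion of the acyl group forms C4–C3, and protonolysis by pivalic acid releases diketone 20 and the catalyst. The phenol oxygen of 20 adds to the benzoyl carbonyl in a 6-exo-trig closure and the hemiketal dehydrates to the aromatic pyranone, forming O1–C2 and ring C. No stereocentre is created, and C2′ is a spectator held as a non-basic carbamate. The step needs C–H activation at the formyl group rather than at the lone aryl C–H (the later C6–H), which the phenoxide chelate secures, and it needs the carbene kept from O–H insertion, which the benzyl ether on the second phenol and the metal-bound first phenol secure. The benzyl carbamate is used because it tolerates the Lewis-acidic silver and rhodium cations at 80 °C.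

Step 11
Reactants: 21 benzyl (2R)-2-[7-(benzyloxy)-5-methoxy-4-oxo-2-phenyl-4H-chromen-8-yl]piperidine-1-carboxylate
Product: 22 7-hydroxy-5-methoxy-2-phenyl-8-[(2R)-piperidin-2-yl]-4H-chromen-4-one (CNP0140822.1)
Conditions: H2 (1 atm), Pd/C, MeOH/EtOAc, rt
Reagents that add atoms: none
Why: Hydrogenolysis over Pd/C cleaves the benzyl ether and the benzyl carbamate (the carbamic acid loses carbon dioxide) in one neutral step at room temperature. The C2=C3 bond of ring C is part of a vinylogous ester conjugated to ring B and should be slow to reduce at 1 atm, and no acid, base or heat reaches the freed ortho-hydroxybenzylamine, so C2′ should keep its configuration.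

## Compound list

1 | 5-methoxyresorcinol | COc1cc(O)cc(O)c1 | starting material
2 | 1-methoxy-3,5-bis(methoxymethoxy)benzene | COCOc1cc(OC)cc(OCOC)c1 | intermediate
3 | 4-methoxy-2,6-bis(methoxymethoxy)phenyllithium | [Li]c1c(OCOC)cc(OC)cc1OCOC | intermediate
4 | 4-methoxy-2,6-bis(methoxymethoxy)benzaldehyde | COCOc1cc(OC)cc(OCOC)c1C=O | intermediate
5 | (S)-2-methylpropane-2-sulfinamide | CC(C)(C)[S@](=O)N | starting material
6 | (S,E)-N-[4-methoxy-2,6-bis(methoxymethoxy)benzylidene]-2-methylpropane-2-sulfinamide | CC(C)(C)[S@](=O)/N=C/c1c(OCOC)cc(OC)cc1OCOC | intermediate
7 | 1-bromo-4-chlorobutane | ClCCCCBr | starting material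
8 | 4-chlorobutylmagnesium bromide | ClCCCC[Mg]Br | intermediate
9 | (S)-N-[(1R)-5-chloro-1-[4-methoxy-2,6-bis(methoxymethoxy)phenyl]pentyl]-2-methylpropane-2-sulfinamide | CC(C)(C)[S@](=O)N[C@H](CCCCCl)c1c(OCOC)cc(OC)cc1OCOC | intermediate
10 | (2R)-1-[(S)-tert-butylsulfinyl]-2-[4-methoxy-2,6-bis(methoxymethoxy)phenyl]piperidine | CC(C)(C)[S@](=O)N1CCCC[C@@H]1c1c(OCOC)cc(OC)cc1OCOC | intermediate
11 | (2R)-2-(2,6-dihydroxy-4-methoxyphenyl)piperidinium chloride | COc1cc(O)c([C@H]2CCCCN2)c(O)c1.Cl | intermediate
12 | benzyl (2R)-2-(2,6-dihydroxy-4-methoxyphenyl)piperidine-1-carboxylate | COc1cc(O)c([C@H]2CCCCN2C(=O)OCc2ccccc2)c(O)c1 | intermediate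
13 | benzyl (2R)-2-[2,6-dihydroxy-3-(hydroxymethyl)-4-methoxyphenyl]piperidine-1-carboxylate | COc1cc(O)c([C@H]2CCCCN2C(=O)OCc2ccccc2)c(O)c1CO | intermediate
14 | benzyl (2R)-2-(3-formyl-2,6-dihydroxy-4-methoxyphenyl)piperidine-1-carboxylate | COc1cc(O)c([C@H]2CCCCN2C(=O)OCc2ccccc2)c(O)c1C=O | intermediate
15 | benzyl (2R)-2-[6-(benzyloxy)-3-formyl-2-hydroxy-4-methoxyphenyl]piperidine-1-carboxylate | COc1cc(OCc2ccccc2)c([C@H]2CCCCN2C(=O)OCc2ccccc2)c(O)c1C=O | intermediate
16 | trimethylsulfoxonium iodide | C[S+](C)(C)=O.[I-] | starting material
17 | benzoyl chloride | O=C(Cl)c1ccccc1 | starting material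
18 | dimethylsulfoxonium methylide | C[S+](C)(=O)[CH2-] | intermediate
19 | dimethylsulfoxonium benzoylmethylide | CS(C)(=O)=CC(=O)c1ccccc1 | intermediate
20 | benzyl (2R)-2-[6-(benzyloxy)-2-hydroxy-4-methoxy-3-(3-oxo-3-phenylpropanoyl)phenyl]piperidine-1-carboxylate | COc1cc(OCc2ccccc2)c([C@H]2CCCCN2C(=O)OCc2ccccc2)c(O)c1C(=O)CC(=O)c1ccccc1 | intermediate
21 | benzyl (2R)-2-[7-(benzyloxy)-5-methoxy-4-oxo-2-phenyl-4H-chromen-8-yl]piperidine-1-carboxylate | COc1cc(OCc2ccccc2)c([C@H]2CCCCN2C(=O)OCc2ccccc2)c2oc(-c3ccccc3)cc(=O)c12 | intermediate
22 | 7-hydroxy-5-methoxy-2-phenyl-8-[(2R)-piperidin-2-yl]-4H-chromen-4-one | COc1cc(O)c([C@H]2CCCCN2)c2oc(-c3ccccc3)cc(=O)c12 | target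

## Step count and least certain steps

Total step count: 11. Longest linear sequence: 10 (steps 1 to 8, 10 and 11; step 9 is a one-step side branch).

**Step 10 (key step).** The formyl C–H metalation may be slow or fail because the directing phenoxide is crowded by the neighbouring piperidinyl carbamate and the formyl group is flanked by the methoxy group. The carbamate carbonyl may also hold the cationic metal, and the sequence may stall at diketone 20 without dehydration. The fallback sets out from 15 and returns at 21. Lithium phenylacetylide (2.2 equiv, THF, −78 °C) adds to the aldehyde to give propargylic alcohol F1. MnO2 in CH2Cl2 oxidises it to ynone F2. Et2NH in EtOH adds to the ynone to give enaminone F3, whose phenol displaces the amine in a 6-endo addition–elimination and closes ring C to 21. C2′ is untouched throughout.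

**Step 4.** Facial selectivity may be poor or inverted if magnesium is held by the ortho acetal oxygens instead of the sulfinyl oxygen, so that an open transition state takes over. Addition to the electron-rich, hindered imine may also be slow. The fallback sets out from 2 (through 3) and returns at 12. Aryllithium 3 opens tert-butyl 2-oxopiperidine-1-carboxylate at −78 °C to give keto carbamate F4. Methanolic HCl removes the carbamate and the acetals and closes cyclic imine F5. Asymmetric hydrogenation ([Ir(cod)Cl]2 with a chiral bisphosphine, H2) then gives amine F6; the ligand hand is chosen to deliver hydride to the Si face of C2′, and the optical purity can be upgraded by crystallising a salt. CbzOSu gives 12.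

**Step 7.** The very electron-rich ring may be formylated a second time, or salicyl alcohol 13 may condense with another arene to diarylmethanes. The fallback sets out from 12 and returns at 14. Vilsmeier–Haack formylation (POCl3, DMF, MeCN, 0 °C) gives iminium chloride F7, which aqueous NaOAc hydrolyses to 14. The ring positions open to the electrophile are the same two equivalent carbons.

**Step 8.** Site selectivity may be lost, with alkylation of the hydrogen-bonded hydroxyl as well. The fallback sets out from 14 and returns at 15. Exhaustive benzylation (excess BnBr, K2CO3, DMF, 60 °C) gives bis-benzyl ether F8. MgBr2·OEt2 in toluene/Et2O at reflux then removes only the benzyl group ortho to the formyl group by chelation, leaving the methyl ether.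

**Step 11.** The C2=C3 bond of ring C may be over-reduced, the benzylic C2′–N bond may be hydrogenolysed once the amine is free, or the product may racemise slowly through reversible ring opening. The fallback sets out from 21 and returns at 22. Acidolysis with TFA and pentamethylbenzene as cation scavenger (rt) cleaves both benzyl groups without hydrogen or metal and makes no further compound (F0).

## Further compounds

F1 | step 10 | benzyl (2R)-2-[6-(benzyloxy)-2-hydroxy-3-(1-hydroxy-3-phenylprop-2-yn-1-yl)-4-methoxyphenyl]piperidine-1-carboxylate (both carbinol epimers) | COc1cc(OCc2ccccc2)c([C@H]2CCCCN2C(=O)OCc2ccccc2)c(O)c1C(O)C#Cc1ccccc1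
F2 | step 10 | benzyl (2R)-2-[6-(benzyloxy)-2-hydroxy-4-methoxy-3-(3-phenylprop-2-ynoyl)phenyl]piperidine-1-carboxylate | COc1cc(OCc2ccccc2)c([C@H]2CCCCN2C(=O)OCc2ccccc2)c(O)c1C(=O)C#Cc1ccccc1
F3 | step 10 | benzyl (2R)-2-[6-(benzyloxy)-3-[3-(diethylamino)-3-phenylprop-2-enoyl]-2-hydroxy-4-methoxyphenyl]piperidine-1-carboxylate | COc1cc(OCc2ccccc2)c([C@H]2CCCCN2C(=O)OCc2ccccc2)c(O)c1C(=O)C=C(N(CC)CC)c1ccccc1
F4 | step 4 | tert-butyl N-[5-[4-methoxy-2,6-bis(methoxymethoxy)phenyl]-5-oxopentyl]carbamate | COCOc1cc(OC)cc(OCOC)c1C(=O)CCCCNC(=O)OC(C)(C)C
F5 | step 4 | 5-methoxy-2-(3,4,5,6-tetrahydropyridin-2-yl)benzene-1,3-diol | COc1cc(O)c(C2=NCCCC2)c(O)c1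
F6 | step 4 | (2R)-2-(2,6-dihydroxy-4-methoxyphenyl)piperidine | COc1cc(O)c([C@H]2CCCCN2)c(O)c1
F7 | step 7 | [(3-{(2R)-1-[(benzyloxy)carbonyl]piperidin-2-yl}-2,4-dihydroxy-6-methoxyphenyl)methylidene]dimethylammonium chloride | COc1cc(O)c([C@H]2CCCCN2C(=O)OCc2ccccc2)c(O)c1C=[N+](C)C.[Cl-]
F8 | step 8 | benzyl (2R)-2-[2,6-bis(benzyloxy)-3-formyl-4-methoxyphenyl]piperidine-1-carboxylate | COc1cc(OCc2ccccc2)c([C@H]2CCCCN2C(=O)OCc2ccccc2)c(OCc2ccccc2)c1C=O
F0 | step 11 | none | none
A1 | alternative 1 | (E)-N-(4-methoxyphenyl)-1-[4-methoxy-2,6-bis(methoxymethoxy)phenyl]methanimine | COCOc1cc(OC)cc(OCOC)c1/C=N/c1ccc(OC)cc1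
A2 | alternative 1 | (E)-1-methoxy-3-(trimethylsilyloxy)buta-1,3-diene | CO/C=C/C(=C)O[Si](C)(C)C
A3 | alternative 1 | (R)-2-[4-methoxy-2,6-bis(methoxymethoxy)phenyl]-1-(4-methoxyphenyl)-2,3-dihydropyridin-4(1H)-one | COCOc1cc(OC)cc(OCOC)c1[C@H]1CC(=O)C=CN1c1ccc(OC)cc1
A4 | alternative 2 | tert-butyl N-[(E)-5-(2,6-dihydroxy-4-methoxyphenyl)pent-4-en-1-yl]carbamate | COc1cc(O)c(/C=C/CCCNC(=O)OC(C)(C)C)c(O)c1
A5 | alternative 2 | tert-butyl (R)-2-(2,6-dihydroxy-4-methoxyphenyl)piperidine-1-carboxylate | COc1cc(O)c([C@H]2CCCCN2C(=O)OC(C)(C)C)c(O)c1
A6 | alternative 3 | tert-butyl N-[(1R)-1-[4-methoxy-2,6-bis(methoxymethoxy)phenyl]but-3-en-1-yl]carbamate | COCOc1cc(OC)cc(OCOC)c1[C@@H](CC=C)NC(=O)OC(C)(C)C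
A7 | alternative 3 | carbon monoxide | [C-]#[O+]
A8 | alternative 3 | tert-butyl (R)-2-[4-methoxy-2,6-bis(methoxymethoxy)phenyl]-3,4-dihydro-2H-pyridine-1-carboxylate | COCOc1cc(OC)cc(OCOC)c1[C@H]1CCC=CN1C(=O)OC(C)(C)C
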